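We decide to carry one number through these flasks, the share the tautomer equilibrium gives, and to try it first on west against south, two flasks that part at the switch.

    starting material ⇌ tautomer (K1 = 0.71, k1 = 0.12 s⁻¹, Ea1 = 76.0 kJ mol⁻¹, ΔH1 = −21.0 kJ mol⁻¹)
    2 starting material → self-condensation product (k2 = 1.1 M⁻¹ s⁻¹, Ea2 = 35.0 kJ mol⁻¹)
    gas ⇌ reagent, rate k3*(csat - [reagent]) (k3 = 0.16 s⁻¹, csat = 47 mM)
    reagent + tautomer → target (k4 = 2.2 M⁻¹ s⁻¹, Ea4 = 56.0 kJ mol⁻¹)
    starting material + reagent → isomer of the product (k5 = 0.58 M⁻¹ s⁻¹, Ea5 = 53.0 kJ mol⁻¹)
    (constants at 35 °C)

| flask | starting material | gas | temperature | time | remark |
|---|---|---|---|---|---|
| west | 0.12 M | 47 mM (held) | 65 °C | 40 s |  |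
| south-east | 0.12 M | 47 mM (held) | 5 °C | 40 s |  |
| south-west | 0.12 M | 47 mM (held) | 35 °C | 40 s |  |
| south | 0.12 M | 47 mM (held) |  | 40 s | at 65 °C until 20 s, from then on at 5 °C |

- the flask with the highest share of target in all that became target or isomer of the product ("all alike" if they lie within 1.5 percentage points) (west / south-east / south-west / south / all alike)
- share of target in all that became target or isomer of the product, west
- share of target in all that became target or isomer of the product, south-east
- share of target in all that became target or isomer of the product, south-west
- share of target in all that became target or isomer of the product, south

- in percentages every species weighs as the starting material in it: one self-condensation product counts as two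
- where a step has two of a species, its rate is k times that concentration squared, and two are used at each turn
- at the start none of reagent is dissolved
- at 35 °C the constants are as listed, elsewhere as the activation energies and enthalpies make them

Target and isomer of the product draw on the same dissolved reagent, so reagent cancels from their ratio. That ratio is the target constant times the tautomer against the isomer constant times the starting material. While tautomer keeps pace with starting material, their ratio is the equilibrium constant, here 0.343 at 65 °C. West then gives 59.1 % target among the two products: this is the equilibrium share, the selectivity at tautomer equilibrium. It applies in west because the relaxation time of the tautomer step, 0.153 s, is shorter than the first half-life by self-condensation, 1.13 s.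

South is the same flask as west until 20 s, so we work with the fraction left at the switch. Self-condensation by itself, whose rate goes with the square of the starting material and so with the square of its part of the pool given by the equilibrium constant, leaves 9.23 % of the pool of starting material and tautomer, and the reagent steps take more. Nearly all of the pool has therefore gone before the cold begins, so south ends beside west: 59.1 %.

In south-west the relaxation time 3.46 s is about as long as the half-life 3.79 s. The tautomer lags at the start, and the equilibrium share there is a ceiling: 72.9 %. In south-east, self-condensation by itself leaves a fraction 29.2 % at the end, while the forward step has made under 9.95 %. Their ratio is less than the equilibrium constant there, and it has been climbing, so the end ratio is not the ratio the products saw. The products form along the whole run, so for south-east we take the tautomer summed over time against the starting material summed over time, with both curves as just reckoned and the dissolved reagent taken as steady: that ratio is 0.117, and it gives 28.2 %. We therefore commit to south-west as the highest.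

The forecast named south-west, with 59 % for west, 29 % for south-east, 68 % for south-west and 58.9 % for south, and said of south: “The pool is essentially consumed by 20 s at 65 °C, so cooling changes almost nothing”.

The simulation gives south-west, with 58.8 % in west, 29.8 % in south-east, 69.6 % in south-west and 58.8 % in south.

West reads 0.30 percentage points from its equilibrium share, and it has come to rest, with conversion >99.9 %. South keeps 0.52 % of starting material and 0.198 % of tautomer, and reads 58.9 % after 400 s. South-west keeps 3.5 % and 2.05 %, and reads 69.4 % at that time. South-east has not come to rest: it holds 24 % of starting material and 6.94 % of tautomer at 40.0 s, and at 400 s its share reads 58.8 %, with target at 13.7 %.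

The neighbour run like south-west at 50 °C has an equilibrium constant of 0.485, so its equilibrium share is 66.0 %. The computed flask gives 65.1 %.

(The rate constants stand for no real mixture; the run is a simulation.)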